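## The problem

Compound 17 is two acylphloroglucinol units held together by one methylene carbon. Ring A is a dearomatised, enolised cyclohexanetrione: C1 carries the hexanoyl group, C2 and C4 are enol carbons, C3 is quaternary with methyl and 3-methylbut-2-enyl (prenyl), C5 carries the bridging CH2 and C6 is the ring carbonyl. Ring B is an aromatic 3-butanoyl-2,4-dihydroxy-6-methoxyphenyl group. Neither carbocycle has to be built, because both oxygenation patterns are those of cheap phloroglucinols; the work lies in substituting them in the right order and in taking ring A out of the aromatic series at C3 only. C3 is the only stereocentre (R in the tautomer drawn); no neighbouring centre can relay configuration to it, and its two ring arms differ only at a distance (hexanoyl on C1 against the benzyl group on C5), so it must be set by an outside element. Several groups limit the conditions: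

- the β-triketone is a strong vinylogous acid that chelates metals and can lose its acyl group under hard base;
- the prenyl alkene adds a neighbouring enol hydroxyl under strong acid and rules out hydrogenation;
- the methylene bridge exchanges between rings under alkali through loss of a quinone methide;
- ring B keeps one free nucleophilic carbon that can react a second time.

The feature that opens the route is the oxygen on C2, which lies between the acyl-bearing C1 and the quaternary C3. In an aromatic 3-methyl acylphloroglucinol this is a phenol oxygen, so an allyl group placed on it can pass to C3 through a six-membered transition state, and because C3 already carries methyl the ring cannot return to a phenol afterwards; a stereocentre in that allyl group can therefore be traded for C3.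

## Retrosynthesis

**Bridge (17 to 10 + 15).** The bond between C5 of ring A and the methylene carbon is cut last. The bridge is the most base-labile element and ring B is achiral, so a late union keeps the stereocentre away from all ring B chemistry. Cutting on the ring A side of the CH2 puts the electrophilic carbon on ring B, as the ortho-quinone methide 16 released from the Mannich base 15. The nucleophile is then the single free ring carbon of the acidic trione 10, so no site has to be chosen on the valuable half. The forward step asks only that 16 be formed without strong base and be trapped at carbon.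

**Ring B (15 to 14 to 13 to 11 + 12).** Three bonds are removed in turn: the aryl–CH2N bond, the O–CH3 bond and the aryl–acyl bond. In 14 the two free ring positions are equivalent, so aminomethylation raises only a question of stoichiometry. The methyl ether is cut before the acyl group because in 13 the hydroxyl para to the ketone is the only one not held in a hydrogen bond and can be methylated alone; acylating a preformed monomethyl ether would give ring isomers. Compounds 11 and 12 are commodity chemicals.

**Unmasking ring A (10 to 9 to 7 + 8).** The two O–CH2OCH3 bonds of 9 are cut first, then the trisubstituted C=C of the prenyl group, which is traced by cross-metathesis to the but-2-enyl group of 7 and to 8. Prenyl is not carried through the stereo-defining step, because an ether with two methyl groups on the carbinol carbon, which would deliver it directly, has no stereocentre. The ether with one methyl group has one, at the price of a single alkene exchange. The forward steps must spare the enol ethers during metathesis and the prenyl alkene during acetal hydrolysis.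

**Quaternary centre (7 to 6).** The bond between C3 and the allylic CH2 is cut and the allyl group is returned to O2 with allylic transposition, which turns dienone 7 into the aromatic ether 6. A direct alkylation of phenol 3 at C3 would have no facial control and would compete with the free C5; a catalytic allylation has the same site problem. This cut instead delivers carbon intramolecularly to the one non-acylated carbon next to O2 and makes the configuration a consequence of a purchasable carbinol centre. The precursor is flat apart from that centre. The forward reaction must run below the temperature at which the allyl group would move on to C5 and the ring would rearomatise.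

**Ether (6 to 4 + 5).** The bond between O2 and the carbinol carbon is cut; forward, a Mitsunobu reaction joins the only free phenol of 4 to 5 with inversion. A cut at the aryl–oxygen bond has no practical forward reaction on so electron-rich a ring. The step asks for direct substitution at a secondary allylic carbon by a hindered, hydrogen-bonded phenol without allylic transposition.

**Aromatic core (4 to 3 to 1 + 2).** The two methoxymethyl ethers are removed, then the aryl–acyl bond. In 3 the hydroxyl that must stay free is the one between methyl and acyl, which is also the most hindered and most strongly hydrogen-bonded, so protecting the other two needs no extra differentiation. The two ring CH positions of 1 are equivalent, so acylation with 2 has one outcome.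

## Roads not taken

**Alternative 1:** Ring A is cut across C2–C3 and C4–C5 and made by a Diels–Alder reaction of the aminosiloxydiene A2 with methacrolein A3 under a chiral diol hydrogen-bond catalyst; acid work-up would release the enone A1.
- Merits: the quaternary centre (methyl against formyl) is set catalytically in a cycloaddition class with a good record for exactly this dienophile, and no aromatic intermediate exists that could rearomatise. In the reliability of the stereo-defining event this road is probably ahead of the chosen one.
- Weak points: A1 has one of the three ring oxygens. Both carbons flanking the quaternary centre must still be oxidised, the formyl group needs a one-carbon homologation before olefination to become prenyl, and the hexanoyl group and the bridge come after that.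
- Comparison: the chosen plan starts with every ring carbon and oxygen in place and changes only two carbons after its key step, so it should be shorter by many steps.

**Alternative 2:** Ring A is cut at C1–C2 and closed by an intramolecular Claisen condensation of the open-chain trioxo ester A5 under alkoxide base, giving A4, which is the same compound as 10.
- Merits: it reaches the late intermediate without protecting groups or alkene exchange, the stereocentre is set early as an α-quaternary β-keto ester and never touched again, and there is no rearomatisation risk. If A5 were in hand, this road would be as short as the chosen one or shorter.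
- Weak points: the 3,5,7-trioxo chain must be assembled next to a non-enolisable quaternary keto ester, which alkoxide can cleave by retro-Claisen attack. The ring closure must also beat O-acylation to a pyran-2,4-dione and aldol closure of the chain methylene next to the pentyl group onto the ketone beside the quaternary carbon.
- Comparison: the chosen plan has a preformed carbocycle, so the mode of ring closure is not in question, and its stereo source is a commercial alcohol rather than an enantioselective alkylation that would need tuning.

**Alternative 3:** The bridge bond C5–CH2 is made the stereo-defining bond. The prochiral trione A7 would add through one of its two enantiotopic enol carbons to the quinone methide A9 (the same species as 16), generated from the benzylic alcohol A8 under a chiral phosphoric acid, to give A6; C-hexanoylation of the last free ring carbon would finish.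
- Merits: it is the shortest and most convergent road, since A7 should come from 1 in one dearomatising prenylation, and every component is achiral.
- Weak points: the catalyst must tell apart two ring carbons that differ only in whether methyl or prenyl stands above them two bonds away. A second benzylation gives an achiral product. The closing C-acylation must be done on a polyphenol whose bridge is labile to the acids and bases that acylation uses.
- Comparison: if that selectivity could be secured, this road would be better in step count. The chosen plan offers a stereospecific transfer whose sense follows from a chair model, and it installs the acyl group first, when that is trivial.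

Key step: step 4

Remark on the chemistry: the enolised triones equilibrate between tautomers; 10 and 17 are drawn and named in the tautomer of the target SMILES, and the same spatial arrangement at the quaternary carbon is 6R in dienones 7 and 9 and 4R in 10 and 17.

## Route

Step 1
Reactants: 1 2-methylbenzene-1,3,5-triol; 2 hexanoyl chloride
Product: 3 1-(2,4,6-trihydroxy-3-methylphenyl)hexan-1-one
Conditions: AlCl3 (3.5 equiv), PhNO2–CH2Cl2, 0 to 45 °C; ice, aq. HCl
Reagents that add atoms: none
Why: Friedel–Crafts C-acylation of a phloroglucinol; the two unsubstituted ring carbons of 1 are equivalent and the first acyl group deactivates the ring towards a second, so one mono-ketone is expected.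

Step 2
Reactants: 3 1-(2,4,6-trihydroxy-3-methylphenyl)hexan-1-one
Product: 4 1-[2-hydroxy-4,6-bis(methoxymethoxy)-3-methylphenyl]hexan-1-one
Conditions: MOMCl (2.2 equiv), iPr2NEt (2.5 equiv), CH2Cl2, 0 °C to rt
Reagents that add atoms: chloromethyl methyl ether, COCCl
Why: Methoxymethylation under amine base; the hydroxyl para to the ketone is unchelated and reacts first, and of the two ortho hydroxyls the one next to the ring hydrogen is the more accessible, whereas the hydroxyl wedged between methyl and acyl is held in the stronger hydrogen bond and is the usual survivor when C-methylated acylphloroglucinols are partially alkylated.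

Step 3
Reactants: 4 1-[2-hydroxy-4,6-bis(methoxymethoxy)-3-methylphenyl]hexan-1-one; 5 (2R)-but-3-en-2-ol
Product: 6 1-[2-[(2S)-but-3-en-2-yloxy]-4,6-bis(methoxymethoxy)-3-methylphenyl]hexan-1-one
Conditions: PPh3, DIAD, PhMe, 0 °C to rt
Reagents that add atoms: none
Why: Mitsunobu etherification; the hydrogen-bonded phenol is acidic enough to protonate the betaine and displaces the activated secondary allylic alcohol by direct substitution with inversion, so (2R)-5 becomes the (2S) ether, and 4 has only this one hydroxyl, which fixes the site.

Step 4
Reactants: 6 1-[2-[(2S)-but-3-en-2-yloxy]-4,6-bis(methoxymethoxy)-3-methylphenyl]hexan-1-one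
Product: 7 (6R)-6-[(2E)-but-2-en-1-yl]-2-hexanoyl-3,5-bis(methoxymethoxy)-6-methylcyclohexa-2,4-dien-1-one
Conditions: Eu(fod)3 [Eu(C10H10F7O2)3] (10 mol%), CHCl3, 45 °C
Reagents that add atoms: none
Why: A concerted suprafacial [3,3]-sigmatropic (aromatic Claisen) shift moves the but-3-en-2-yl group from O2 to the methyl-bearing ortho carbon C3, speeded by Eu(fod)3 held in the six-membered chelate of ether and ketone oxygens. The closest known reaction type is the lanthanide-catalysed aromatic Claisen rearrangement of enantioenriched secondary allyl aryl ethers with 1,3-chirality transfer, which here stops at the ortho-dienone because C3 has no hydrogen to lose. No ring is closed; one C–C bond (C3 to the allyl terminus) and the quaternary stereocentre are formed while the carbinol centre is consumed. The new centre is controlled by that carbinol centre: in the chair transition state its methyl group is pseudo-equatorial, which gives the E alkene and brings the allyl terminus to the face of C3 that turns the S ether into the R dienone. The step needs site selectivity (C3 over the acyl-bearing C1), geometric selectivity (E over Z, since a Z product would have the opposite configuration) and restraint from the onward Cope shift to C5. C1 is deactivated by the coordinated acyl group and an adduct there could only revert. The Cope shift would have to bond the methyl-substituted allyl terminus to a carbon flanked by two methoxymethoxy groups, whereas the first shift is helped by the α-methyl group and by the catalyst, so 45 °C should separate the two. The product is a doubly vinylogous ester, which should place it below the aryl ether in energy and hold it against reversal.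

Step 5
Reactants: 7 (6R)-6-[(2E)-but-2-en-1-yl]-2-hexanoyl-3,5-bis(methoxymethoxy)-6-methylcyclohexa-2,4-dien-1-one; 8 2-methylbut-2-ene
Product: 9 (6R)-2-hexanoyl-3,5-bis(methoxymethoxy)-6-methyl-6-(3-methylbut-2-en-1-yl)cyclohexa-2,4-dien-1-one
Conditions: second-generation Grubbs catalyst RuCl2(=CHPh)(PCy3)(H2IMes) (5 mol%), 8 (large excess)–CH2Cl2, 40 °C
Reagents that add atoms: none
Why: Olefin cross-metathesis; the disubstituted but-2-enyl alkene exchanges its ethylidene end for the isopropylidene end of 8, the trisubstituted product and the oxygenated ring alkenes are inert to the catalyst, and the quaternary centre is not touched.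

Step 6
Reactants: 9 (6R)-2-hexanoyl-3,5-bis(methoxymethoxy)-6-methyl-6-(3-methylbut-2-en-1-yl)cyclohexa-2,4-dien-1-one
Product: 10 (4R)-2-hexanoyl-3,5-dihydroxy-4-methyl-4-(3-methylbut-2-en-1-yl)cyclohexa-2,5-dien-1-one
Conditions: 2 M aq. HCl, THF, 0 °C to rt
Reagents that add atoms: none
Why: Hydrolysis of two methoxymethyl enol ethers; as vinylogous acetal esters they should cleave far more readily than aryl methoxymethyl ethers, so dilute acid at or below room temperature should suffice and leave the prenyl alkene alone, and the quaternary centre has no α-hydrogen and cannot epimerise.

Step 7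
Reactants: 11 benzene-1,3,5-triol; 12 butanoyl chloride
Product: 13 1-(2,4,6-trihydroxyphenyl)butan-1-one
Conditions: AlCl3 (3.5 equiv), PhNO2–CH2Cl2, 0 to 45 °C; ice, aq. HCl
Reagents that add atoms: none
Why: Friedel–Crafts C-acylation; all three ring carbons of 11 are equivalent and one equivalent of 12 limits the reaction to the mono-ketone.

Step 8
Reactants: 13 1-(2,4,6-trihydroxyphenyl)butan-1-one
Product: 14 1-(2,6-dihydroxy-4-methoxyphenyl)butan-1-one
Conditions: Me2SO4 (1.0 equiv), K2CO3 (1.0 equiv), acetone, rt
Reagents that add atoms: dimethyl sulfate, COS(=O)(=O)OC
Why: Williamson methylation with one equivalent of electrophile; the two ortho hydroxyls are tied up in hydrogen bonds to the ketone, so the more acidic, unchelated para hydroxyl is alkylated selectively.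

Step 9
Reactants: 14 1-(2,6-dihydroxy-4-methoxyphenyl)butan-1-one
Product: 15 1-[3-[(dimethylamino)methyl]-2,6-dihydroxy-4-methoxyphenyl]butan-1-one
Conditions: [Me2N=CH2]I (0.95 equiv), Et3N (1.0 equiv), CH2Cl2, 0 °C to rt
Reagents that add atoms: N,N-dimethylmethaniminium iodide, C=[N+](C)C.[I-]
Why: Mannich aminomethylation of an electron-rich phenol with a preformed iminium salt; the two free ring positions of 14 are equivalent, and a slight deficit of the salt keeps the reaction at one aminomethyl group.

Step 10
Reactants: 10 (4R)-2-hexanoyl-3,5-dihydroxy-4-methyl-4-(3-methylbut-2-en-1-yl)cyclohexa-2,5-dien-1-one; 15 1-[3-[(dimethylamino)methyl]-2,6-dihydroxy-4-methoxyphenyl]butan-1-one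
Product: 17 (4R)-2-[(3-butanoyl-2,4-dihydroxy-6-methoxyphenyl)methyl]-6-hexanoyl-3,5-dihydroxy-4-methyl-4-(3-methylbut-2-en-1-yl)cyclohexa-2,5-dien-1-one, via ortho-quinone methide 16 (not isolated)
Conditions: 15 (1.2 equiv), 1,4-dioxane, 90 °C, N2 stream
Reagents that add atoms: none
Why: Proton transfer from the acidic trione 10 to the amine of 15 and warming expel dimethylamine and give the ortho-quinone methide 16, to which the only free ring carbon of 10 (C5) adds in a Michael reaction, and rearomatisation of ring B completes the bridge; this is the standard alkylation of 1,3-dicarbonyl compounds by phenolic Mannich bases, it needs no strong base, and it does not involve the quaternary centre.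

## Compound list

1 | 2-methylbenzene-1,3,5-triol | Cc1c(O)cc(O)cc1O | starting material
2 | hexanoyl chloride | CCCCCC(=O)Cl | starting material
3 | 1-(2,4,6-trihydroxy-3-methylphenyl)hexan-1-one | CCCCCC(=O)c1c(O)c(C)c(O)cc1O | intermediate
4 | 1-[2-hydroxy-4,6-bis(methoxymethoxy)-3-methylphenyl]hexan-1-one | CCCCCC(=O)c1c(O)c(C)c(OCOC)cc1OCOC | intermediate
5 | (2R)-but-3-en-2-ol | C[C@@H](O)C=C | starting material
6 | 1-[2-[(2S)-but-3-en-2-yloxy]-4,6-bis(methoxymethoxy)-3-methylphenyl]hexan-1-one | CCCCCC(=O)c1c(O[C@@H](C)C=C)c(C)c(OCOC)cc1OCOC | intermediate
7 | (6R)-6-[(2E)-but-2-en-1-yl]-2-hexanoyl-3,5-bis(methoxymethoxy)-6-methylcyclohexa-2,4-dien-1-one | CCCCCC(=O)C1=C(OCOC)C=C(OCOC)[C@@](C)(C/C=C/C)C1=O | intermediate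
8 | 2-methylbut-2-ene | CC=C(C)C | starting material
9 | (6R)-2-hexanoyl-3,5-bis(methoxymethoxy)-6-methyl-6-(3-methylbut-2-en-1-yl)cyclohexa-2,4-dien-1-one | CCCCCC(=O)C1=C(OCOC)C=C(OCOC)[C@@](C)(CC=C(C)C)C1=O | intermediate
10 | (4R)-2-hexanoyl-3,5-dihydroxy-4-methyl-4-(3-methylbut-2-en-1-yl)cyclohexa-2,5-dien-1-one | CCCCCC(=O)C1=C(O)[C@](C)(CC=C(C)C)C(O)=CC1=O | intermediate
11 | benzene-1,3,5-triol | Oc1cc(O)cc(O)c1 | starting material
12 | butanoyl chloride | CCCC(=O)Cl | starting material
13 | 1-(2,4,6-trihydroxyphenyl)butan-1-one | CCCC(=O)c1c(O)cc(O)cc1O | intermediate
14 | 1-(2,6-dihydroxy-4-methoxyphenyl)butan-1-one | CCCC(=O)c1c(O)cc(OC)cc1O | intermediate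
15 | 1-[3-[(dimethylamino)methyl]-2,6-dihydroxy-4-methoxyphenyl]butan-1-one | CCCC(=O)c1c(O)cc(OC)c(CN(C)C)c1O | intermediate
16 | 2-butanoyl-3-hydroxy-5-methoxy-6-methylidenecyclohexa-2,4-dien-1-one | CCCC(=O)C1=C(O)C=C(OC)C(=C)C1=O | intermediate (not isolated)
17 | (4R)-2-[(3-butanoyl-2,4-dihydroxy-6-methoxyphenyl)methyl]-6-hexanoyl-3,5-dihydroxy-4-methyl-4-(3-methylbut-2-en-1-yl)cyclohexa-2,5-dien-1-one | CCCCCC(=O)C1=C(O)[C@](C)(CC=C(C)C)C(O)=C(Cc2c(OC)cc(O)c(C(=O)CCC)c2O)C1=O | target

## Step count and risks

Total: 10 steps. Longest linear sequence: 7 steps (steps 1 to 6, then step 10); the ring B branch is steps 7 to 9.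

**Step 4 (key step).** The most likely failure is that the allyl group does not stop at C3: a second [3,3] shift to the unsubstituted C5 followed by enolisation would rearomatise ring A and erase the stereocentre, and this outcome is the thermodynamically preferred one. A second risk is partial ionisation of the metal-bound ether to an allyl cation and a phenoxide, which would lower the chirality transfer.
Fallback (from 6, back at 10): block C5 before the shift.
- N-Bromosuccinimide should brominate the only ring CH of 6 to 1-[3-bromo-6-[(2S)-but-3-en-2-yloxy]-2,4-bis(methoxymethoxy)-5-methylphenyl]hexan-1-one F1.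
- The same [3,3] shift, which may now also be run without Lewis acid in hot toluene, should give (6R)-4-bromo-6-[(2E)-but-2-en-1-yl]-2-hexanoyl-3,5-bis(methoxymethoxy)-6-methylcyclohexa-2,4-dien-1-one F2. A further shift to C5 can no longer end in a phenol and can only revert.
- Cross-metathesis with 8 as in step 5 should give (6R)-4-bromo-2-hexanoyl-3,5-bis(methoxymethoxy)-6-methyl-6-(3-methylbut-2-en-1-yl)cyclohexa-2,4-dien-1-one F3.
- Dilute acid as in step 6 should give (4S)-2-bromo-6-hexanoyl-3,5-dihydroxy-4-methyl-4-(3-methylbut-2-en-1-yl)cyclohexa-2,5-dien-1-one F4; the descriptor changes with the bromine, the geometry does not.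
- Zn dust in acetic acid reduces this 2-bromo-1,3-dione to 10.

**Step 3.** The phenol is flanked on both sides and hydrogen-bonded, so the substitution may be slow. The activated allylic alcohol may then react with allylic transposition (giving the linear but-2-enyl ether), eliminate, or ionise with loss of configuration.
Fallback (from 4, back at 6): replace the Mitsunobu reaction by a propargylic displacement. Commercial (2R)-but-3-yn-2-ol is converted with methanesulfonyl chloride and Et3N into (2R)-but-3-yn-2-yl methanesulfonate F5. This alkylates the phenoxide of 4 (K2CO3, DMF) by direct substitution with inversion, an alkyne having little tendency to transposed attack, and gives 1-[2-[(2S)-but-3-yn-2-yloxy]-4,6-bis(methoxymethoxy)-3-methylphenyl]hexan-1-one F6. Semi-hydrogenation over Lindlar catalyst (Pd on CaCO3 poisoned with Pb(OAc)2, quinoline, H2) then gives 6.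

**Step 10.** The quinone methide may add to the free ring carbon of ring B in the product or in 15 instead of to 10, giving oligomers. Under the amine set free, the bridge may also reopen by retro-Michael loss of the quinone methide and exchange between rings.
Fallback (from 10, back at 17): reverse the roles so that ring A carries the electrophilic carbon. The iminium iodide of step 9 aminomethylates the only free ring carbon of 10 to (4R)-2-[(dimethylamino)methyl]-6-hexanoyl-3,5-dihydroxy-4-methyl-4-(3-methylbut-2-en-1-yl)cyclohexa-2,5-dien-1-one F7. Warming F7 with an excess of 14 expels dimethylamine to give (6S)-4-hexanoyl-5-hydroxy-6-methyl-2-methylidene-6-(3-methylbut-2-en-1-yl)cyclohex-4-ene-1,3-dione F8 in the flask, and a free ring carbon of 14 adds to it to give 17. The excess of the cheap phenol suppresses double alkylation.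

**Step 6.** While the acetals are being hydrolysed, a freed enol hydroxyl next to C3 may add to the acid-activated prenyl alkene and close a dimethyl-dihydropyran ring.
Fallback (from 7, back at 10): change the order so that acid never meets the prenyl group. Dilute acid on 7, whose disubstituted alkene is far less prone to protonation, gives (4R)-4-[(2E)-but-2-en-1-yl]-2-hexanoyl-3,5-dihydroxy-4-methylcyclohexa-2,5-dien-1-one F9, and cross-metathesis of F9 with 8 under the conditions of step 5 gives 10.

Further compounds
F1 | step 4 | 1-[3-bromo-6-[(2S)-but-3-en-2-yloxy]-2,4-bis(methoxymethoxy)-5-methylphenyl]hexan-1-one | CCCCCC(=O)c1c(O[C@@H](C)C=C)c(C)c(OCOC)c(Br)c1OCOC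
F2 | step 4 | (6R)-4-bromo-6-[(2E)-but-2-en-1-yl]-2-hexanoyl-3,5-bis(methoxymethoxy)-6-methylcyclohexa-2,4-dien-1-one | CCCCCC(=O)C1=C(OCOC)C(Br)=C(OCOC)[C@@](C)(C/C=C/C)C1=O
F3 | step 4 | (6R)-4-bromo-2-hexanoyl-3,5-bis(methoxymethoxy)-6-methyl-6-(3-methylbut-2-en-1-yl)cyclohexa-2,4-dien-1-one | CCCCCC(=O)C1=C(OCOC)C(Br)=C(OCOC)[C@@](C)(CC=C(C)C)C1=O
F4 | step 4 | (4S)-2-bromo-6-hexanoyl-3,5-dihydroxy-4-methyl-4-(3-methylbut-2-en-1-yl)cyclohexa-2,5-dien-1-one | CCCCCC(=O)C1=C(O)[C@](C)(CC=C(C)C)C(O)=C(Br)C1=O
F5 | step 3 | (2R)-but-3-yn-2-yl methanesulfonate | C[C@@H](OS(C)(=O)=O)C#C
F6 | step 3 | 1-[2-[(2S)-but-3-yn-2-yloxy]-4,6-bis(methoxymethoxy)-3-methylphenyl]hexan-1-one | CCCCCC(=O)c1c(O[C@@H](C)C#C)c(C)c(OCOC)cc1OCOC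
F7 | step 10 | (4R)-2-[(dimethylamino)methyl]-6-hexanoyl-3,5-dihydroxy-4-methyl-4-(3-methylbut-2-en-1-yl)cyclohexa-2,5-dien-1-one | CCCCCC(=O)C1=C(O)[C@](C)(CC=C(C)C)C(O)=C(CN(C)C)C1=O
F8 | step 10 | (6S)-4-hexanoyl-5-hydroxy-6-methyl-2-methylidene-6-(3-methylbut-2-en-1-yl)cyclohex-4-ene-1,3-dione | CCCCCC(=O)C1=C(O)[C@](C)(CC=C(C)C)C(=O)C(=C)C1=O
F9 | step 6 | (4R)-4-[(2E)-but-2-en-1-yl]-2-hexanoyl-3,5-dihydroxy-4-methylcyclohexa-2,5-dien-1-one | CCCCCC(=O)C1=C(O)[C@](C)(C/C=C/C)C(O)=CC1=O
A1 | alternative 1 | (1R)-1-methyl-4-oxocyclohex-2-ene-1-carbaldehyde | O=C1C=C[C@](C)(C=O)CC1
A2 | alternative 1 | (1E)-3-[tert-butyl(dimethyl)silyl]oxy-N,N-dimethylbuta-1,3-dien-1-amine | CN(C)/C=C/C(=C)O[Si](C)(C)C(C)(C)C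
A3 | alternative 1 | 2-methylprop-2-enal (methacrolein) | CC(=C)C=O
A4 | alternative 2 | (4R)-2-hexanoyl-3,5-dihydroxy-4-methyl-4-(3-methylbut-2-en-1-yl)cyclohexa-2,5-dien-1-one | CCCCCC(=O)C1=C(O)[C@](C)(CC=C(C)C)C(O)=CC1=O
A5 | alternative 2 | methyl (2R)-2-methyl-2-(3-methylbut-2-en-1-yl)-3,5,7-trioxododecanoate | COC(=O)[C@](C)(CC=C(C)C)C(=O)CC(=O)CC(=O)CCCCC
A6 | alternative 3 | (4S)-2-[(3-butanoyl-2,4-dihydroxy-6-methoxyphenyl)methyl]-3,5-dihydroxy-4-methyl-4-(3-methylbut-2-en-1-yl)cyclohexa-2,5-dien-1-one | O=C1C=C(O)[C@](C)(CC=C(C)C)C(O)=C1Cc1c(OC)cc(O)c(C(=O)CCC)c1O
A7 | alternative 3 | 3,5-dihydroxy-4-methyl-4-(3-methylbut-2-en-1-yl)cyclohexa-2,5-dien-1-one | CC(C)=CCC1(C)C(O)=CC(=O)C=C1O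
A8 | alternative 3 | 1-[2,6-dihydroxy-3-(hydroxymethyl)-4-methoxyphenyl]butan-1-one | CCCC(=O)c1c(O)cc(OC)c(CO)c1O
A9 | alternative 3 | 2-butanoyl-3-hydroxy-5-methoxy-6-methylidenecyclohexa-2,4-dien-1-one | CCCC(=O)C1=C(O)C=C(OC)C(=C)C1=O
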